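**Retrosynthetic overview**

1. Rings: A is the 3,5-dihydroxyphenoxy end ring, B and D are the two 1,2,3-triaryloxy-5-hydroxy rings, C is the 2,6-dihydroxy-1,4-dioxy ring between them, and E/E' are the three biaryl units. The strategy rests on the biaryl bond from C5 of ring E (ether oxygen on C1, oxygens on C2, C4, C6) to C1' of ring E', which carries oxygen on all four ortho carbons (C4, C6, C2', C6').
2. That bond is not made by aryl–aryl coupling. Ring E' is grown on an ethoxyethynyl group at C5 of ring E by benzannulation with 3-ethoxycyclobutenone (new bonds C1'–C6' and C2'–C3'), once, for a common biaryl phenol that is used three times.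
3. Five of the six diaryl ether bonds come from fluoride displacement on fluorobenzaldehydes, each formyl carbon then being exchanged for the next phenol oxygen by Baeyer–Villiger oxidation: ring D and ring B from 2,6-difluoro-4-methoxybenzaldehyde, ring C from 4-fluoro-2,6-dimethoxybenzaldehyde.
4. Ring A is added last by copper-catalysed O-arylation of the middle phenol of ring B with 1-iodo-3,5-dimethoxybenzene, and BBr3 then cleaves 15 methyl and 9 ethyl ethers.
5. Order of ring formation: E' is the only ring that is built; rings E, D, C, B and A enter as benzenoid building blocks in that order.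

Key step: step 5

Assumption: 3-ethoxycyclobut-2-en-1-one, 2,6-difluoro-4-methoxybenzaldehyde and 4-fluoro-2,6-dimethoxybenzaldehyde are taken as purchasable building blocks.
Abbreviation used in names: BAO = 2,4,6-trimethoxy-3-(2,4,6-triethoxyphenyl)phenoxy, the protected biaryl unit bound through the C1 oxygen of ring E.

**Route**

Step 1
Reactants: 1 2,4,6-trimethoxybenzaldehyde
Product: 3 2,4,6-trimethoxyphenol, via 2,4,6-trimethoxyphenyl formate 2 (not isolated)
Conditions: mCPBA, CH2Cl2, 0 °C to rt; then K2CO3 (cat.), MeOH, rt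
Reagents that add atoms: mCPBA (3-chloroperoxybenzoic acid), OOC(=O)c1cccc(Cl)c1
Why: Baeyer–Villiger (Dakin-type) oxidation of an electron-rich benzaldehyde, in which the trimethoxyphenyl group migrates to oxygen in the Criegee adduct in preference to hydride and the aryl formate 2 is cleaved by base-catalysed methanolysis.

Step 2
Reactants: 3 2,4,6-trimethoxyphenol
Product: 4 2-(benzyloxy)-1,3,5-trimethoxybenzene
Conditions: BnBr, K2CO3, DMF, rt
Reagents that add atoms: benzyl bromide, BrCc1ccccc1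
Why: Williamson O-benzylation of the phenoxide, which marks the one oxygen of ring E (C1) that must later be freed beside three methyl ethers.

Step 3
Reactants: 4 2-(benzyloxy)-1,3,5-trimethoxybenzene
Product: 5 2-(benzyloxy)-4-iodo-1,3,5-trimethoxybenzene
Conditions: NIS (1.0 equiv), MeCN, 0 °C to rt, dark
Reagents that add atoms: N-iodosuccinimide, O=C1CCC(=O)N1I
Why: Electrophilic aromatic iodination at one of two equivalent CH positions, each activated by two ortho methoxy groups, with one equivalent of NIS limiting the reaction to the mono-iodide.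

Step 4
Reactants: 5 2-(benzyloxy)-4-iodo-1,3,5-trimethoxybenzene; 6 ethoxyacetylene
Product: 9 2-(benzyloxy)-4-(ethoxyethynyl)-1,3,5-trimethoxybenzene, via lithium ethoxyacetylide 7 (not isolated), via ethoxyethynylzinc chloride 8 (not isolated)
Conditions: 6, n-BuLi, THF, −78 °C; ZnCl2, −78 to 0 °C; then 5, Pd(PPh3)4 (5 mol %), THF, rt to 50 °C; filtration through Et3N-deactivated silica
Reagents that add atoms: none
Why: Negishi coupling in which the alkynylzinc chloride 8 transmetallates to the arylpalladium iodide formed by oxidative addition of 5 to zerovalent palladium, the slim sp carbon coupling even between two ortho methoxy groups.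

Step 5
Reactants: 9 2-(benzyloxy)-4-(ethoxyethynyl)-1,3,5-trimethoxybenzene; 10 3-ethoxycyclobut-2-en-1-one (1.5 equiv)
Product: 15 2-[3-(benzyloxy)-2,4,6-trimethoxyphenyl]-3,5-diethoxyphenol, via vinylketene 11 (not isolated), via vinylcyclobutenone 12 (not isolated), via dienylketene 13 (not isolated), via cyclohexadienone 14 (not isolated)
Conditions: toluene, 80 °C until 9 is consumed, then 110 °C, Ar; then KOH, MeOH, rt
Reagents that add atoms: none
Why: This is a Danheiser benzannulation: cyclobutenone 10 opens by 4π electrocyclic ring opening to vinylketene 11, whose ketene C=C adds [2+2] across the ynol ether of 9 to give the 4-vinylcyclobutenone 12. Compound 12 opens again (4π) to dienylketene 13, and ring E' closes by thermal 6π electrocyclisation between the ketene carbon and the terminal CH2 to dienone 14, which tautomerises to phenol 15; the new bonds are C1'–C6' and C2'–C3', while C5'–C6' is the cleaved and re-formed bond of 10. The closest known reaction type is the benzannulation of cyclobutenones with alkoxy- and siloxyalkynes to 3-oxygenated phenols. No stereocentre is formed, and the biaryl axis needs no control because ring E' becomes symmetric about it in step 6 and in the target. The selectivity needed is the orientation of the ketene–alkyne cycloaddition: the ethoxy oxygen makes the aryl-bearing alkyne carbon nucleophilic, so it bonds to the electrophilic ketene carbonyl carbon and the aryl group ends between OH and OEt. The linear alkyne keeps the two ortho methoxy groups of ring E away from the bond-forming carbons, the temperature stays below that of ethylene loss from the ethyl ynol ether until 9 is consumed, and methanolic KOH returns any 15 acylated by surplus ketene.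

Step 6
Reactants: 15 2-[3-(benzyloxy)-2,4,6-trimethoxyphenyl]-3,5-diethoxyphenol
Product: 16 2-(benzyloxy)-1,3,5-trimethoxy-4-(2,4,6-triethoxyphenyl)benzene
Conditions: EtI, K2CO3, DMF, 60 °C
Reagents that add atoms: iodoethane, CCI
Why: Williamson O-ethylation, which makes ring E' a symmetric 2,4,6-triethoxyphenyl group so that the hindered biaryl axis is not a stereogenic element in any later intermediate.

Step 7
Reactants: 16 2-(benzyloxy)-1,3,5-trimethoxy-4-(2,4,6-triethoxyphenyl)benzene
Product: 17 2,4,6-trimethoxy-3-(2,4,6-triethoxyphenyl)phenol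
Conditions: H2 (1 atm), 10% Pd/C, EtOAc–EtOH, rt
Reagents that add atoms: none
Why: Hydrogenolysis of the benzyl aryl ether over palladium, to which methyl and ethyl aryl ethers are inert, so that only the C1 oxygen of ring E is freed.

Step 8
Reactants: 17 2,4,6-trimethoxy-3-(2,4,6-triethoxyphenyl)phenol (2.2 equiv); 18 2,6-difluoro-4-methoxybenzaldehyde
Product: 19 4-methoxy-2,6-bis(BAO)benzaldehyde
Conditions: Cs2CO3, DMSO, 120 °C, Ar
Reagents that add atoms: none
Why: Twofold nucleophilic aromatic substitution by addition–elimination, each fluorine being ortho to the formyl group that stabilises the Meisenheimer adduct attacked by the caesium phenoxide of 17.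

Step 9
Reactants: 19 4-methoxy-2,6-bis(BAO)benzaldehyde
Product: 21 4-methoxy-2,6-bis(BAO)phenol, via aryl formate 20 (not isolated)
Conditions: mCPBA, CH2Cl2, 0 °C to rt; then K2CO3 (cat.), MeOH, rt
Reagents that add atoms: mCPBA (3-chloroperoxybenzoic acid), OOC(=O)c1cccc(Cl)c1
Why: Baeyer–Villiger (Dakin-type) oxidation in which the aryl group with two ortho and one para oxygen donors migrates, methanolysis of formate 20 then freeing the C1 phenol of ring D with the C4 oxygen already methylated.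

Step 10
Reactants: 21 4-methoxy-2,6-bis(BAO)phenol; 22 4-fluoro-2,6-dimethoxybenzaldehyde (2 equiv)
Product: 23 2,6-dimethoxy-4-[4-methoxy-2,6-bis(BAO)phenoxy]benzaldehyde
Conditions: Cs2CO3, DMSO, 130 °C, Ar
Reagents that add atoms: none
Why: Nucleophilic aromatic substitution at a fluorine para to the formyl group, where the flanked phenoxide of 21 attacks a ring carbon (C4 of ring C) whose two ortho positions are CH.

Step 11
Reactants: 23 2,6-dimethoxy-4-[4-methoxy-2,6-bis(BAO)phenoxy]benzaldehyde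
Product: 25 2,6-dimethoxy-4-[4-methoxy-2,6-bis(BAO)phenoxy]phenol, via aryl formate 24 (not isolated)
Conditions: mCPBA, CH2Cl2, 0 °C to rt; then K2CO3 (cat.), MeOH, rt
Reagents that add atoms: mCPBA (3-chloroperoxybenzoic acid), OOC(=O)c1cccc(Cl)c1
Why: Baeyer–Villiger (Dakin-type) oxidation of a 2,6-dimethoxy-4-aryloxybenzaldehyde, aryl migration and methanolysis of formate 24 placing the phenol on C1 of ring C between the two methoxy groups.

Step 12
Reactants: 17 2,4,6-trimethoxy-3-(2,4,6-triethoxyphenyl)phenol; 18 2,6-difluoro-4-methoxybenzaldehyde (3 equiv)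
Product: 26 2-fluoro-4-methoxy-6-(BAO)benzaldehyde
Conditions: K2CO3, DMF, 70 °C
Reagents that add atoms: none
Why: Nucleophilic aromatic substitution held at the first fluorine by an excess of 18 and a lower temperature, the aryloxy group that enters making the second fluoride less reactive.

Step 13
Reactants: 25 2,6-dimethoxy-4-[4-methoxy-2,6-bis(BAO)phenoxy]phenol; 26 2-fluoro-4-methoxy-6-(BAO)benzaldehyde (1.5 equiv)
Product: 27 2-{2,6-dimethoxy-4-[4-methoxy-2,6-bis(BAO)phenoxy]phenoxy}-4-methoxy-6-(BAO)benzaldehyde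
Conditions: Cs2CO3, DMSO, 130 °C, Ar
Reagents that add atoms: none
Why: Second nucleophilic aromatic substitution at the remaining ortho-fluorine of 26 by the caesium phenoxide of 25, the same type of displacement as the second one in step 8.

Step 14
Reactants: 27 2-{2,6-dimethoxy-4-[4-methoxy-2,6-bis(BAO)phenoxy]phenoxy}-4-methoxy-6-(BAO)benzaldehyde
Product: 29 2-{2,6-dimethoxy-4-[4-methoxy-2,6-bis(BAO)phenoxy]phenoxy}-4-methoxy-6-(BAO)phenol, via aryl formate 28 (not isolated)
Conditions: mCPBA, CH2Cl2, 0 °C to rt; then K2CO3 (cat.), MeOH, rt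
Reagents that add atoms: mCPBA (3-chloroperoxybenzoic acid), OOC(=O)c1cccc(Cl)c1
Why: Baeyer–Villiger (Dakin-type) oxidation in which the oxygen-rich ring B migrates, methanolysis of formate 28 freeing the phenol on C1 of ring B.

Step 15
Reactants: 29 2-{2,6-dimethoxy-4-[4-methoxy-2,6-bis(BAO)phenoxy]phenoxy}-4-methoxy-6-(BAO)phenol; 30 1-iodo-3,5-dimethoxybenzene (3 equiv)
Product: 31 1-(3,5-dimethoxyphenoxy)-2-{2,6-dimethoxy-4-[4-methoxy-2,6-bis(BAO)phenoxy]phenoxy}-4-methoxy-6-(BAO)benzene
Conditions: CuI (20 mol %), picolinic acid (40 mol %), K3PO4, DMSO, 90 °C, Ar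
Reagents that add atoms: none
Why: Ullmann-type copper-catalysed diaryl ether coupling, the CuI–picolinic acid system being one that couples 2,6-disubstituted phenols and the aryl iodide having no ortho substituent.

Step 16
Reactants: 31 1-(3,5-dimethoxyphenoxy)-2-{2,6-dimethoxy-4-[4-methoxy-2,6-bis(BAO)phenoxy]phenoxy}-4-methoxy-6-(BAO)benzene
Product: 32 target CNP0294555.0
Conditions: BBr3 (large excess), CH2Cl2, −78 °C to rt; then H2O, 0 °C; work-up and chromatography under Ar
Reagents that add atoms: none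
Why: Lewis acid ether cleavage in which BBr3 binds each alkyl aryl ether oxygen and bromide removes methyl or ethyl by SN2, diaryl ether and biaryl bonds staying intact and hydrolysis of the aryl borates freeing all 24 hydroxyl groups.

**Compound list**

BAO = 2,4,6-trimethoxy-3-(2,4,6-triethoxyphenyl)phenoxy.

1 | 2,4,6-trimethoxybenzaldehyde | COc1cc(OC)c(C=O)c(OC)c1 | starting material
2 | 2,4,6-trimethoxyphenyl formate | COc1cc(OC)c(OC=O)c(OC)c1 | intermediate (not isolated)
3 | 2,4,6-trimethoxyphenol | COc1cc(OC)c(O)c(OC)c1 | intermediate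
4 | 2-(benzyloxy)-1,3,5-trimethoxybenzene | COc1cc(OC)c(OCc2ccccc2)c(OC)c1 | intermediate
5 | 2-(benzyloxy)-4-iodo-1,3,5-trimethoxybenzene | COc1cc(OC)c(OCc2ccccc2)c(OC)c1I | intermediate
6 | ethoxyacetylene | CCOC#C | starting material
7 | lithium ethoxyacetylide | CCOC#C[Li] | intermediate (not isolated)
8 | ethoxyethynylzinc chloride | CCOC#C[Zn]Cl | intermediate (not isolated)
9 | 2-(benzyloxy)-4-(ethoxyethynyl)-1,3,5-trimethoxybenzene | CCOC#Cc1c(OC)cc(OC)c(OCc2ccccc2)c1OC | intermediate
10 | 3-ethoxycyclobut-2-en-1-one | CCOC1=CC(=O)C1 | starting material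
11 | 3-ethoxybuta-1,3-dien-1-one (vinylketene) | C=C(OCC)C=C=O | intermediate (not isolated)
12 | 2-[3-(benzyloxy)-2,4,6-trimethoxyphenyl]-3-ethoxy-4-(1-ethoxyethenyl)cyclobut-2-en-1-one (racemic) | C=C(OCC)C1C(OCC)=C(c2c(OC)cc(OC)c(OCc3ccccc3)c2OC)C1=O | intermediate (not isolated)
13 | 2-[3-(benzyloxy)-2,4,6-trimethoxyphenyl]-3,5-diethoxyhexa-1,3,5-trien-1-one (ketene carbon and ethoxyvinyl group cis on C3=C4) | O=C=C(c1c(OC)cc(OC)c(OCc2ccccc2)c1OC)/C(OCC)=C\C(OCC)=C | intermediate (not isolated)
14 | 2-[3-(benzyloxy)-2,4,6-trimethoxyphenyl]-3,5-diethoxycyclohexa-2,4-dien-1-one | O=C1CC(OCC)=CC(OCC)=C1c1c(OC)cc(OC)c(OCc2ccccc2)c1OC | intermediate (not isolated)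
15 | 2-[3-(benzyloxy)-2,4,6-trimethoxyphenyl]-3,5-diethoxyphenol | CCOc1cc(O)c(-c2c(OC)cc(OC)c(OCc3ccccc3)c2OC)c(OCC)c1 | intermediate
16 | 2-(benzyloxy)-1,3,5-trimethoxy-4-(2,4,6-triethoxyphenyl)benzene | CCOc1cc(OCC)c(-c2c(OC)cc(OC)c(OCc3ccccc3)c2OC)c(OCC)c1 | intermediate
17 | 2,4,6-trimethoxy-3-(2,4,6-triethoxyphenyl)phenol | CCOc1cc(OCC)c(-c2c(OC)cc(OC)c(O)c2OC)c(OCC)c1 | intermediate
18 | 2,6-difluoro-4-methoxybenzaldehyde | COc1cc(F)c(C=O)c(F)c1 | starting material
19 | 4-methoxy-2,6-bis(BAO)benzaldehyde | O=Cc1c(Oc2c(OC)cc(OC)c(-c3c(OCC)cc(OCC)cc3OCC)c2OC)cc(OC)cc1Oc1c(OC)cc(OC)c(-c2c(OCC)cc(OCC)cc2OCC)c1OC | intermediate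
20 | 4-methoxy-2,6-bis(BAO)phenyl formate | O=COc1c(Oc2c(OC)cc(OC)c(-c3c(OCC)cc(OCC)cc3OCC)c2OC)cc(OC)cc1Oc1c(OC)cc(OC)c(-c2c(OCC)cc(OCC)cc2OCC)c1OC | intermediate (not isolated)
21 | 4-methoxy-2,6-bis(BAO)phenol | Oc1c(Oc2c(OC)cc(OC)c(-c3c(OCC)cc(OCC)cc3OCC)c2OC)cc(OC)cc1Oc1c(OC)cc(OC)c(-c2c(OCC)cc(OCC)cc2OCC)c1OC | intermediate
22 | 4-fluoro-2,6-dimethoxybenzaldehyde | COc1cc(F)cc(OC)c1C=O | starting material
23 | 2,6-dimethoxy-4-[4-methoxy-2,6-bis(BAO)phenoxy]benzaldehyde | O=Cc1c(OC)cc(Oc2c(Oc3c(OC)cc(OC)c(-c4c(OCC)cc(OCC)cc4OCC)c3OC)cc(OC)cc2Oc2c(OC)cc(OC)c(-c3c(OCC)cc(OCC)cc3OCC)c2OC)cc1OC | intermediate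
24 | 2,6-dimethoxy-4-[4-methoxy-2,6-bis(BAO)phenoxy]phenyl formate | O=COc1c(OC)cc(Oc2c(Oc3c(OC)cc(OC)c(-c4c(OCC)cc(OCC)cc4OCC)c3OC)cc(OC)cc2Oc2c(OC)cc(OC)c(-c3c(OCC)cc(OCC)cc3OCC)c2OC)cc1OC | intermediate (not isolated)
25 | 2,6-dimethoxy-4-[4-methoxy-2,6-bis(BAO)phenoxy]phenol | Oc1c(OC)cc(Oc2c(Oc3c(OC)cc(OC)c(-c4c(OCC)cc(OCC)cc4OCC)c3OC)cc(OC)cc2Oc2c(OC)cc(OC)c(-c3c(OCC)cc(OCC)cc3OCC)c2OC)cc1OC | intermediate
26 | 2-fluoro-4-methoxy-6-(BAO)benzaldehyde | O=Cc1c(F)cc(OC)cc1Oc1c(OC)cc(OC)c(-c2c(OCC)cc(OCC)cc2OCC)c1OC | intermediate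
27 | 2-{2,6-dimethoxy-4-[4-methoxy-2,6-bis(BAO)phenoxy]phenoxy}-4-methoxy-6-(BAO)benzaldehyde | O=Cc1c(Oc2c(OC)cc(Oc3c(Oc4c(OC)cc(OC)c(-c5c(OCC)cc(OCC)cc5OCC)c4OC)cc(OC)cc3Oc3c(OC)cc(OC)c(-c4c(OCC)cc(OCC)cc4OCC)c3OC)cc2OC)cc(OC)cc1Oc1c(OC)cc(OC)c(-c2c(OCC)cc(OCC)cc2OCC)c1OC | intermediate
28 | 2-{2,6-dimethoxy-4-[4-methoxy-2,6-bis(BAO)phenoxy]phenoxy}-4-methoxy-6-(BAO)phenyl formate | O=COc1c(Oc2c(OC)cc(Oc3c(Oc4c(OC)cc(OC)c(-c5c(OCC)cc(OCC)cc5OCC)c4OC)cc(OC)cc3Oc3c(OC)cc(OC)c(-c4c(OCC)cc(OCC)cc4OCC)c3OC)cc2OC)cc(OC)cc1Oc1c(OC)cc(OC)c(-c2c(OCC)cc(OCC)cc2OCC)c1OC | intermediate (not isolated)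
29 | 2-{2,6-dimethoxy-4-[4-methoxy-2,6-bis(BAO)phenoxy]phenoxy}-4-methoxy-6-(BAO)phenol | Oc1c(Oc2c(OC)cc(Oc3c(Oc4c(OC)cc(OC)c(-c5c(OCC)cc(OCC)cc5OCC)c4OC)cc(OC)cc3Oc3c(OC)cc(OC)c(-c4c(OCC)cc(OCC)cc4OCC)c3OC)cc2OC)cc(OC)cc1Oc1c(OC)cc(OC)c(-c2c(OCC)cc(OCC)cc2OCC)c1OC | intermediate
30 | 1-iodo-3,5-dimethoxybenzene | COc1cc(I)cc(OC)c1 | starting material
31 | 1-(3,5-dimethoxyphenoxy)-2-{2,6-dimethoxy-4-[4-methoxy-2,6-bis(BAO)phenoxy]phenoxy}-4-methoxy-6-(BAO)benzene (pentadeca-O-methyl nona-O-ethyl ether of the target) | COc1cc(OC)cc(Oc2c(Oc3c(OC)cc(Oc4c(Oc5c(OC)cc(OC)c(-c6c(OCC)cc(OCC)cc6OCC)c5OC)cc(OC)cc4Oc4c(OC)cc(OC)c(-c5c(OCC)cc(OCC)cc5OCC)c4OC)cc3OC)cc(OC)cc2Oc2c(OC)cc(OC)c(-c3c(OCC)cc(OCC)cc3OCC)c2OC)c1 | intermediate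
32 | target CNP0294555.0: ring A (3,5-dihydroxyphenoxy) on C1 of ring B; ring B with C2–O–C1 of ring C, C6–O–biaryl unit and C4–OH; ring C with 2,6-dihydroxy groups and C4–O–C1 of ring D; ring D with biaryl units on the C2 and C6 oxygens and C4–OH; each biaryl unit is 2,4,6-trihydroxy-3-(2,4,6-trihydroxyphenyl)phenoxy | Oc1cc(O)cc(Oc2c(Oc3c(O)cc(Oc4c(Oc5c(O)cc(O)c(-c6c(O)cc(O)cc6O)c5O)cc(O)cc4Oc4c(O)cc(O)c(-c5c(O)cc(O)cc5O)c4O)cc3O)cc(O)cc2Oc2c(O)cc(O)c(-c3c(O)cc(O)cc3O)c2O)c1 | target

**Step count and risks**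

Total step count: 16. Longest linear sequence: 15 steps (steps 1 to 11 and 13 to 16); step 12 is a one-step branch from 17.

Steps most likely to fail:

Step 5. The ethyl ynol ether of 9 may lose ethylene by retro-ene fragmentation, or be hydrated, before cyclobutenone 10 has opened. The cycloaddition at the aryl-bearing alkyne carbon, which sits between two ortho methoxy groups, may also be too slow at a temperature that 9 tolerates. The fallback makes the same vinylketene by elimination instead of by thermal ring opening. It sets out from 9: (2E)-3-ethoxybut-2-enoyl chloride F1, prepared from (2E)-3-ethoxybut-2-enoic acid with oxalyl chloride, would be added slowly together with Et3N to 9 in CH2Cl2 at 0 °C to rt. 1,4-Dehydrochlorination of F1 gives vinylketene 11, which is trapped by 9 as cyclobutenone 12. Once no ynol ether is left, the solvent is changed to toluene and heating at 80 to 110 °C takes 12 through 13 and 14. The fallback comes back to the route at 15.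

Step 13. The fluoride of 26 is deactivated by two oxygen donors and shielded by the neighbouring biaryl unit, so displacement may stall while the electron-rich phenoxide of 25 is degraded at the temperature required. The fallback replaces the second fluoride displacement by a copper-catalysed coupling that is helped by the ortho formyl group. It sets out from 17: 2-bromo-6-fluoro-4-methoxybenzaldehyde F2 would be made from 1-bromo-3-fluoro-5-methoxybenzene by lithiation between the two halogens (LDA, THF, −78 °C) and formylation with DMF. Phenol 17 displaces only the fluoride of F2 (K2CO3, DMF, 70 °C) to give 2-bromo-4-methoxy-6-(BAO)benzaldehyde F3. Ullmann coupling of F3 with phenol 25 (CuI, N,N-dimethylglycine, Cs2CO3, dioxane, 100 °C) then comes back to the route at 27.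

Step 15. The phenol of 29 sits between two large aryloxy groups, so copper phenoxide formation or the C–O bond-forming step may be too slow, and the electron-rich phenoxide may be oxidised instead. The fallback is a metal-free arylation with a diaryliodonium salt, a reaction known to tolerate ortho-disubstituted phenols. Iodide 30 would be oxidised with mCPBA and TsOH in MeCN and the product treated with 1,3,5-trimethoxybenzene to give (3,5-dimethoxyphenyl)(2,4,6-trimethoxyphenyl)iodonium 4-methylbenzenesulfonate F4. Setting out from 29, the potassium phenoxide (t-BuOK, THF–toluene, rt to 40 °C) would take the 3,5-dimethoxyphenyl group from F4, the trimethoxyphenyl group acting as the non-transferred ligand. The fallback comes back to the route at 31.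

Further compounds
F1 | step 5 | (2E)-3-ethoxybut-2-enoyl chloride | CCO/C(C)=C/C(=O)Cl
F2 | step 13 | 2-bromo-6-fluoro-4-methoxybenzaldehyde | COc1cc(F)c(C=O)c(Br)c1
F3 | step 13 | 2-bromo-4-methoxy-6-[2,4,6-trimethoxy-3-(2,4,6-triethoxyphenyl)phenoxy]benzaldehyde | O=Cc1c(Br)cc(OC)cc1Oc1c(OC)cc(OC)c(-c2c(OCC)cc(OCC)cc2OCC)c1OC
F4 | step 15 | (3,5-dimethoxyphenyl)(2,4,6-trimethoxyphenyl)iodonium 4-methylbenzenesulfonate | COc1cc(OC)cc([I+]c2c(OC)cc(OC)cc2OC)c1.Cc1ccc(cc1)S(=O)(=O)[O-]
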